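The runs were generated by integration on assumed constants, noise included.

If substrate follows first-order decay, the common logarithm of its amount falls on a straight line, so I worked in powers of ten.

| flask | substrate | reagent | remark | time |
|---|---|---|---|---|
| elm | 0.10 M | 1.7 equiv | run made earlier |  |
| ash | 0.10 M | 2.6 equiv | run made earlier |  |
| winter | 0.10 M | 1.20 equiv |  | 20 h |
| spring | 0.10 M | 1.20 equiv |  | 10 h |

| run | time / h | substrate / % | intermediate / % | target / % |
|---|---|---|---|---|
| elm | 0.667 | 97 | 2 | 0 |
| elm | 1.00 | 94 | 6 | 0 |
| elm | 1.33 | 95 | 9 | 0 |
| elm | 2.50 | 88 | 11 | 2 |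
| elm | 3.00 | 85 | 13 | 2 |
| elm | 5.00 | 78 | 18 | 3 |
| elm | 8.00 | 67 | 27 | 2 |
| ash | 1.00 | 94 | 5 | 0 |
| ash | 2.50 | 90 | 12 | 0 |
| ash | 3.00 | 88 | 13 | 4 |
| ash | 5.00 | 79 | 18 | 0 |
| ash | 6.00 | 75 | 21 | 2 |
| ash | 8.00 | 70 | 23 | 4 |

(each reading ± 1.5 percentage points)

- the numbers in the tables scatter with a standard deviation of 1.5 percentage points
- a reading or a percentage of target counts all its forms, free or not

* which of these there is most of at the end, counted by the substrate in it, winter (target / intermediate / substrate)
* which of these there is most of at the end, counted by the substrate in it, spring (target / intermediate / substrate)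
* the largest of these amounts at the end, in percent of the substrate charged, winter
* the largest of these amounts at the end, in percent of the substrate charged, spring

After 8.00 h, elm held 67% substrate on 1.7 equiv of reagent, and ash held 70% on 2.6 equiv. I read that gap as no clear effect of reagent, and I carried this untested to 1.20 equiv. The mean fall was 0.164 of a power of ten, and a halving is 0.301. So τ, the half-life of substrate, was 14.6 h.

I held two times against each other: τ and the time of the flask. At that time elm and ash read target at 2% and 4%, and intermediate at 27% and 23%. So I took the lost substrate to stand as intermediate, and I expected substrate and intermediate to cross near a ratio of one between the flask's time and τ. Spring stood at 0.683, with 62.3% substrate by my reckoning, so I named substrate. Winter stood at 1.37, with 38.8% substrate. I named intermediate there, provided target stayed under 22 percentage points.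

The forecast said “so the first step shows no measurable dependence on reagent over this range”. It gave intermediate at 45% (38% to 56%) for winter, and substrate at 61% (56% to 66%) for spring.

Winter gave intermediate at 49.4%, and spring gave substrate at 62.4%.

    substrate → intermediate (k = 1.31 × 10⁻⁵ s⁻¹)
    crystals ⇌ target, rate k2*(cs2 - [target]) while solid is left; crystals form when [target] > cs2 (solubility = 1.10 mM, k = 1.79 × 10⁻⁴ s⁻¹)
    reagent ⇌ dormant form (K = 0.338, k = 9.72 × 10⁻⁶ s⁻¹)
    reagent + intermediate → target (k = 5.80 × 10⁻⁵ L mol⁻¹ s⁻¹)

Neither flask had come to rest. Spring read at 25 h stood at 1.71 half-lives, past the crossing, and τ gives 30.5% substrate. Spring at that time held 30.8% substrate, with intermediate at 53.3%. Winter taken on to 200 h lost 3.69 more powers of ten of substrate, where τ counted 3.70, and reached 0.00801%. Its intermediate fell from 49.4% to 18.9%, and its target, crystals counted, climbed from 11.7% to 81.1%.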